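A leftover in this flask can be read as a count: how many turnovers the reagent G paid for, and how many it did not.

    X ⇌ D (K1 = 0.87, k1 = 0.10 s⁻¹)
    G + L → Z + E (k2 = 260 M⁻¹ s⁻¹)
    X + G → J + E (k3 = 170 M⁻¹ s⁻¹)
    G + J → L + E (k4 = 15 M⁻¹ s⁻¹)

X 0.0050 M; G 5.50 mM; time 4.0 min

1. at 4.0 min, what has stopped the reaction, if anything has (it is still moving / G has run out first / all of X has reacted)
2. L at 4.0 min, in percent of the X charged
3. J at 4.0 min, in percent of the X charged

- the reaction counts as stopped when no species that holds the X changes by six tenths of a point or more over the second half of the time
- run time (flask): 4.0 min

Every step that takes G gives one E and lifts one X one rung up the ladder X, J, L, Z, whereas the exchange of X with D takes no G. In fractions of the X charged, 1.10 is the turnover count, the G charged over the X charged. J holds one turnover, L 2 and Z 3, so the top of the ladder costs more than the count, and G is the limiting reagent.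

With G as charged, X halves by its capture in 0.74 s and J halves in 0.14 min, both shorter than 4.0 min, so the reckoning expects G to be used up within the run. Then J, plus 2 L, plus 3 Z equals the count.

Two more relations close the sum. At the start X goes to J 9.3 times as fast as to D, so the guess is that 9.66% stays unbound and 90.3% is held by J, L and Z. L is lost faster than J, so L is taken as a steady intermediate, and since G multiplies both its making and its loss, L over J is 0.0577. Solving gives J 78.3% and L 4.51%.

The forecast, G has run out first with L 4.5% and J 76%, puts J below this reckoning, and its grounds are “L stays low because it goes on to Z much faster than it forms from J”.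

At 4.0 min the flask reads: G has run out first, with G at 0% of its charge, L 3.92% and J 71.6%, while X and D together hold 14.3%. Step by step, X was captured while G was there, half of that turnover being done by 0.822 s, and G stood at 0.736% of its charge at 0.400 min. From 2.00 min, with G at 0%, the amounts stand as they do at the end. J, plus 2 L, plus 3 Z adds to 1.10 against the count of 1.10. In the neighbour flask charged with 0.0033 M of G, the count is 0.660, the same sum gives 0.660, and 21% of the charge remains as X.

(The numbers are made up; no experiment stands behind them.)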